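**Plan**

- Numbering runs from the aryl ketone carbon (C1) along the chain to C12. Apart from the benzene ring the target is acyclic, and its C9 ketone lies between the allylic C8 methylene and the alkenyl carbon C10 (a skipped dienone), which a neutral three-component carbonylation can build.
- Retrosynthesis cuts, in order: the two aryl O–Si bonds; C8–C9 and C9–C10 together (allylic chloride + CO + alkenylstannane); the C8–Cl/C8–O bond back to a prenyl methyl group; the C1–aryl bond (aldehyde + arylmagnesium bromide); the C3–C4 bond (SN2' allylic alkylation).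
- Forward: a C1–C3 allylic phosphate from but-3-yn-1-ol is joined to the C4–C8 homoprenyl Grignard reagent, the aryl ketone is installed at C1, C8 is oxidised and chlorinated, and the C9–C12 end is added with CO. No ring is formed at any stage.
- Stereochemistry: the only stereocentre, C3 (R), is set by the copper-catalysed enantioselective SN2' alkylation. The E C6=C7 geometry comes from the E-selective selenium dioxide oxidation and is kept through the syn-allylpalladium intermediate.

Key step: step 13

Assumption: the facial sense of the chiral copper–carbene catalyst in step 4 is not predicted here; the ligand enantiomer that gives (R) at C3 is taken to be used, both ligand enantiomers being accessible.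

**Route**

Step 1
Reactants: 1 but-3-yn-1-ol
Product: 2 tert-butyl(but-3-yn-1-yloxy)dimethylsilane
Conditions: TBSCl, imidazole, CH2Cl2, 0 °C to rt
Reagents that add atoms: tert-butyldimethylsilyl chloride CC(C)(C)[Si](C)(C)Cl
Why: Imidazole-promoted silylation of the primary alcohol (silyl ether formation) masks the C1 oxygen for the organoaluminium and Grignard chemistry that follows.

Step 2
Reactants: 2 tert-butyl(but-3-yn-1-yloxy)dimethylsilane
Product: 5 (2E)-5-(tert-butyldimethylsilyloxy)-3-methylpent-2-en-1-ol, via alkenyldimethylalane 3 (not isolated), via lithium alkenylaluminate 4 (not isolated)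
Conditions: Me3Al, Cp2ZrCl2 (cat.), CH2Cl2, 0 °C to rt; then n-BuLi, THF/hexane, −30 °C; (CH2O)n, −30 °C to rt
Reagents that add atoms: trimethylaluminium C[Al](C)C; formaldehyde (as paraformaldehyde) C=O
Why: Zirconium-catalysed syn carboalumination of the terminal alkyne (Negishi carboalumination) puts the methyl group on the internal carbon and aluminium cis to it, and the aluminate formed with n-BuLi adds to formaldehyde with retention, so the trisubstituted alkene should form as the E isomer only.

Step 3
Reactants: 5 (2E)-5-(tert-butyldimethylsilyloxy)-3-methylpent-2-en-1-ol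
Product: 6 diethyl (2E)-5-(tert-butyldimethylsilyloxy)-3-methylpent-2-en-1-yl phosphate
Conditions: (EtO)2P(O)Cl, Et3N, DMAP (cat.), CH2Cl2, 0 °C
Reagents that add atoms: diethyl chlorophosphate CCOP(=O)(Cl)OCC
Why: Phosphorylation of the primary allylic alcohol supplies the leaving group that copper-catalysed SN2' substitution needs, without touching the alkene geometry.

Step 4
Reactants: 6 diethyl (2E)-5-(tert-butyldimethylsilyloxy)-3-methylpent-2-en-1-yl phosphate; 7 5-bromo-2-methylpent-2-ene
Product: 9 tert-butyl{[(3R)-3-ethenyl-3,7-dimethyloct-6-en-1-yl]oxy}dimethylsilane, via homoprenylmagnesium bromide 8 (not isolated)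
Conditions: 7, Mg, Et2O (gives 8); then 6, Cu(OTf)2 (2 mol%), chiral hydroxyalkyl-imidazolinium salt (3 mol%, bidentate carbene precursor), Et2O, −78 to −40 °C, slow addition of 8
Reagents that add atoms: none
Why: Copper-catalysed enantioselective allylic alkylation (SN2' substitution) of a gamma,gamma-disubstituted E allylic phosphate by a primary alkyl Grignard reagent: the carbene-bound alkylcopper of monovalent copper adds at C3 anti to the phosphate on the alkene face selected by the chiral ligand, and reductive elimination from the trivalent copper allyl forms the C3–C4 bond, the quaternary (R) centre and the vinyl group.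

Step 5
Reactants: 9 tert-butyl{[(3R)-3-ethenyl-3,7-dimethyloct-6-en-1-yl]oxy}dimethylsilane
Product: 10 (3R)-3-ethenyl-3,7-dimethyloct-6-en-1-ol
Conditions: Bu4NF, THF, 0 °C to rt
Reagents that add atoms: none
Why: Fluoride cleavage of the only silyl ether present (desilylation) frees the C1 alcohol.

Step 6
Reactants: 10 (3R)-3-ethenyl-3,7-dimethyloct-6-en-1-ol
Product: 11 (3R)-3-ethenyl-3,7-dimethyloct-6-enal
Conditions: Dess–Martin periodinane, CH2Cl2, 0 °C to rt
Reagents that add atoms: none
Why: Dess–Martin oxidation converts the primary alcohol into the aldehyde under neutral conditions, and the quaternary C3 carries no hydrogen, so nothing can epimerise.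

Step 7
Reactants: 12 4-bromobenzene-1,3-diol (4-bromoresorcinol)
Product: 13 1-bromo-2,4-bis(tert-butyldimethylsilyloxy)benzene
Conditions: TBSCl, imidazole, DMF, rt
Reagents that add atoms: tert-butyldimethylsilyl chloride CC(C)(C)[Si](C)(C)Cl
Why: Double silylation of the phenols (silyl ether formation) gives an aryl bromide that tolerates magnesium insertion and carries groups removable at the end under nearly neutral conditions.

Step 8
Reactants: 13 1-bromo-2,4-bis(tert-butyldimethylsilyloxy)benzene; 11 (3R)-3-ethenyl-3,7-dimethyloct-6-enal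
Product: 15 (3R)-1-[2,4-bis(tert-butyldimethylsilyloxy)phenyl]-3-ethenyl-3,7-dimethyloct-6-en-1-ol, via arylmagnesium bromide 14 (not isolated)
Conditions: 13, Mg, LiCl, THF, rt (gives 14); then 11, −40 to 0 °C; quench at −20 °C with pH 7 buffer
Reagents that add atoms: none
Why: Magnesium insertion into the aryl bromide and 1,2-addition to the aldehyde (Grignard addition) form the C1–aryl bond; the C1 carbinol arises as both epimers, which is immaterial because it is oxidised next, and the cold quench should keep the ortho silyl group from migrating to the alkoxide.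

Step 9
Reactants: 15 (3R)-1-[2,4-bis(tert-butyldimethylsilyloxy)phenyl]-3-ethenyl-3,7-dimethyloct-6-en-1-ol
Product: 16 (3R)-1-[2,4-bis(tert-butyldimethylsilyloxy)phenyl]-3-ethenyl-3,7-dimethyloct-6-en-1-one
Conditions: Dess–Martin periodinane, CH2Cl2, 0 °C to rt
Reagents that add atoms: none
Why: Dess–Martin oxidation of the benzylic secondary alcohol gives the aryl ketone and removes the uncontrolled C1 centre.

Step 10
Reactants: 16 (3R)-1-[2,4-bis(tert-butyldimethylsilyloxy)phenyl]-3-ethenyl-3,7-dimethyloct-6-en-1-one
Product: 17 (3R,6E)-1-[2,4-bis(tert-butyldimethylsilyloxy)phenyl]-3-ethenyl-8-hydroxy-3,7-dimethyloct-6-en-1-one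
Conditions: SeO2 (0.3 equiv), t-BuOOH, salicylic acid (cat.), CH2Cl2, rt
Reagents that add atoms: selenium dioxide O=[Se]=O; tert-butyl hydroperoxide CC(C)(C)OO
Why: Selenium dioxide allylic oxidation (ene reaction, then [2,3]-sigmatropic shift) attacks the more substituted end of the C6=C7 alkene and oxidises the methyl group trans to the chain, giving the E primary allylic alcohol; the vinyl group has no allylic hydrogen and the hindered C2 methylene should be slow under these catalytic conditions.

Step 11
Reactants: 17 (3R,6E)-1-[2,4-bis(tert-butyldimethylsilyloxy)phenyl]-3-ethenyl-8-hydroxy-3,7-dimethyloct-6-en-1-one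
Product: 19 (3R,6E)-1-[2,4-bis(tert-butyldimethylsilyloxy)phenyl]-8-chloro-3-ethenyl-3,7-dimethyloct-6-en-1-one, via allylic mesylate 18 (not isolated)
Conditions: MsCl, 2,4,6-collidine, LiCl, DMF, 0 °C
Reagents that add atoms: lithium chloride [Li+].[Cl-]
Why: Mesylation and in situ SN2 displacement by chloride at the primary allylic carbon (conversion of an allylic alcohol into the chloride under collidine buffering) should proceed without allylic transposition or loss of the E geometry, and the ketone and aryl silyl ethers are inert.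

Step 12
Reactants: 20 1-bromo-2-methylprop-1-ene
Product: 22 tributyl(2-methylprop-1-en-1-yl)stannane, via 2-methylprop-1-enylmagnesium bromide 21 (not isolated)
Conditions: Mg, THF, reflux (gives 21); then Bu3SnCl, 0 °C to rt
Reagents that add atoms: tributyltin chloride CCCC[Sn](Cl)(CCCC)CCCC
Why: Grignard formation from the alkenyl bromide and transmetalation to tin (stannylation of an organomagnesium reagent) gives the alkenylstannane.

Step 13
Reactants: 19 (3R,6E)-1-[2,4-bis(tert-butyldimethylsilyloxy)phenyl]-8-chloro-3-ethenyl-3,7-dimethyloct-6-en-1-one; 22 tributyl(2-methylprop-1-en-1-yl)stannane; 23 carbon monoxide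
Product: 24 (3R,6E)-1-[2,4-bis(tert-butyldimethylsilyloxy)phenyl]-3-ethenyl-3,7,11-trimethyldodeca-6,10-diene-1,9-dione
Conditions: Pd2(dba)3 (2.5 mol%), PPh3 (10 mol%), CO (3 bar), THF, 50 °C
Reagents that add atoms: none
Why: Zerovalent palladium formed from Pd2(dba)3 and PPh3 ionises the C8–Cl bond of 19 to the syn eta-3-allyl complex of divalent palladium, CO inserts at the unsubstituted C8 terminus to give a but-3-enoyl palladium species, the alkenyl group of 22 is transferred from tin, and reductive elimination forms the C9–C10 bond and returns zerovalent palladium. The closest known reaction type is the carbonylative Stille coupling of allylic chlorides with alkenyl- and arylstannanes to give beta,gamma-unsaturated ketones. No ring is closed and no stereocentre is formed; C3 is remote and untouched. Three selectivities are needed: acylation at C8 and not at C6, which the alkyl-substituted and more hindered C6 terminus secures; retention of the E C6=C7 geometry, which follows because the E chloride gives the syn allyl complex directly; and ketone formation in place of direct allyl–alkenyl coupling, which the CO pressure and the slow transmetalation of the beta,beta-disubstituted alkenylstannane secure. The medium holds neither acid nor base, so the C8 methylene of 24 is not enolised and C6=C7 does not move into conjugation with C9, while the aryl ketone, the aryl silyl ethers and the hindered C3 vinyl group stay out of the reaction.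

Step 14
Reactants: 24 (3R,6E)-1-[2,4-bis(tert-butyldimethylsilyloxy)phenyl]-3-ethenyl-3,7,11-trimethyldodeca-6,10-diene-1,9-dione
Product: 25 (3R,6E)-1-(2,4-dihydroxyphenyl)-3-ethenyl-3,7,11-trimethyldodeca-6,10-diene-1,9-dione
Conditions: KHF2, MeOH, rt
Reagents that add atoms: none
Why: Bifluoride cleaves the two aryl silyl ethers (fluoride desilylation) in a weakly acidic medium in which the C8 methylene is not enolised, so the skipped dienone should survive and C3 is untouched.

**Compound list**

1 | but-3-yn-1-ol | C#CCCO | starting material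
2 | tert-butyl(but-3-yn-1-yloxy)dimethylsilane | C#CCCO[Si](C)(C)C(C)(C)C | intermediate
3 | [(1E)-4-(tert-butyldimethylsilyloxy)-2-methylbut-1-en-1-yl]dimethylalane | C[Al](C)/C=C(\C)CCO[Si](C)(C)C(C)(C)C | intermediate
4 | lithium butyl[(1E)-4-(tert-butyldimethylsilyloxy)-2-methylbut-1-en-1-yl]dimethylaluminate | [Li+].CCCC[Al-](C)(C)/C=C(\C)CCO[Si](C)(C)C(C)(C)C | intermediate
5 | (2E)-5-(tert-butyldimethylsilyloxy)-3-methylpent-2-en-1-ol | OC/C=C(\C)CCO[Si](C)(C)C(C)(C)C | intermediate
6 | diethyl (2E)-5-(tert-butyldimethylsilyloxy)-3-methylpent-2-en-1-yl phosphate | CCOP(=O)(OCC)OC/C=C(\C)CCO[Si](C)(C)C(C)(C)C | intermediate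
7 | 5-bromo-2-methylpent-2-ene | CC(C)=CCCBr | starting material
8 | (4-methylpent-3-en-1-yl)magnesium bromide | CC(C)=CCC[Mg]Br | intermediate
9 | tert-butyl{[(3R)-3-ethenyl-3,7-dimethyloct-6-en-1-yl]oxy}dimethylsilane | C=C[C@](C)(CCC=C(C)C)CCO[Si](C)(C)C(C)(C)C | intermediate
10 | (3R)-3-ethenyl-3,7-dimethyloct-6-en-1-ol | C=C[C@](C)(CCC=C(C)C)CCO | intermediate
11 | (3R)-3-ethenyl-3,7-dimethyloct-6-enal | C=C[C@](C)(CCC=C(C)C)CC=O | intermediate
12 | 4-bromobenzene-1,3-diol | Oc1ccc(Br)c(O)c1 | starting material
13 | 1-bromo-2,4-bis(tert-butyldimethylsilyloxy)benzene | CC(C)(C)[Si](C)(C)Oc1ccc(Br)c(O[Si](C)(C)C(C)(C)C)c1 | intermediate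
14 | [2,4-bis(tert-butyldimethylsilyloxy)phenyl]magnesium bromide | Br[Mg]c1ccc(O[Si](C)(C)C(C)(C)C)cc1O[Si](C)(C)C(C)(C)C | intermediate
15 | (3R)-1-[2,4-bis(tert-butyldimethylsilyloxy)phenyl]-3-ethenyl-3,7-dimethyloct-6-en-1-ol (both C1 epimers) | C=C[C@](C)(CCC=C(C)C)CC(O)c1ccc(O[Si](C)(C)C(C)(C)C)cc1O[Si](C)(C)C(C)(C)C | intermediate
16 | (3R)-1-[2,4-bis(tert-butyldimethylsilyloxy)phenyl]-3-ethenyl-3,7-dimethyloct-6-en-1-one | C=C[C@](C)(CCC=C(C)C)CC(=O)c1ccc(O[Si](C)(C)C(C)(C)C)cc1O[Si](C)(C)C(C)(C)C | intermediate
17 | (3R,6E)-1-[2,4-bis(tert-butyldimethylsilyloxy)phenyl]-3-ethenyl-8-hydroxy-3,7-dimethyloct-6-en-1-one | C=C[C@](C)(CC/C=C(\C)CO)CC(=O)c1ccc(O[Si](C)(C)C(C)(C)C)cc1O[Si](C)(C)C(C)(C)C | intermediate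
18 | (3R,6E)-1-[2,4-bis(tert-butyldimethylsilyloxy)phenyl]-3-ethenyl-3,7-dimethyl-8-(methylsulfonyloxy)oct-6-en-1-one | C=C[C@](C)(CC/C=C(\C)COS(C)(=O)=O)CC(=O)c1ccc(O[Si](C)(C)C(C)(C)C)cc1O[Si](C)(C)C(C)(C)C | intermediate
19 | (3R,6E)-1-[2,4-bis(tert-butyldimethylsilyloxy)phenyl]-8-chloro-3-ethenyl-3,7-dimethyloct-6-en-1-one | C=C[C@](C)(CC/C=C(\C)CCl)CC(=O)c1ccc(O[Si](C)(C)C(C)(C)C)cc1O[Si](C)(C)C(C)(C)C | intermediate
20 | 1-bromo-2-methylprop-1-ene | CC(C)=CBr | starting material
21 | (2-methylprop-1-en-1-yl)magnesium bromide | CC(C)=C[Mg]Br | intermediate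
22 | tributyl(2-methylprop-1-en-1-yl)stannane | CC(C)=C[Sn](CCCC)(CCCC)CCCC | intermediate
23 | carbon monoxide | [C-]#[O+] | starting material
24 | (3R,6E)-1-[2,4-bis(tert-butyldimethylsilyloxy)phenyl]-3-ethenyl-3,7,11-trimethyldodeca-6,10-diene-1,9-dione | C=C[C@](C)(CC/C=C(\C)CC(=O)C=C(C)C)CC(=O)c1ccc(O[Si](C)(C)C(C)(C)C)cc1O[Si](C)(C)C(C)(C)C | intermediate
25 | (3R,6E)-1-(2,4-dihydroxyphenyl)-3-ethenyl-3,7,11-trimethyldodeca-6,10-diene-1,9-dione | C=C[C@](C)(CC/C=C(\C)CC(=O)C=C(C)C)CC(=O)c1ccc(O)cc1O | target

**Count and risks**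

Total step count: 14. Longest linear sequence: 12 steps (steps 1–6, 8–11, 13 and 14, from but-3-yn-1-ol).

Steps most likely to fail:

1. Step 4. The chiral copper catalyst may discriminate poorly between the methyl and the 2-silyloxyethyl group at C3, giving low enantiomeric purity, or direct SN2 coupling at the primary carbon may compete and give the linear alkene. The fallback is a stereospecific lithiation–borylation followed by Zweifel olefination; it sets out from Grignard reagent 8 and returns to the route at 9.
   - Purchased (S)-butane-1,3-diol F1 is silylated at the primary hydroxyl (TBSCl, imidazole) to (S)-4-(tert-butyldimethylsilyloxy)butan-2-ol F2. This is acylated with 2,4,6-triisopropylbenzoyl chloride (Et3N, DMAP), with retention, to (S)-4-(tert-butyldimethylsilyloxy)butan-2-yl 2,4,6-triisopropylbenzoate F3.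
   - Reagent 8 is trapped with 2-isopropoxy-5,5-dimethyl-1,3,2-dioxaborinane to give 5,5-dimethyl-2-(4-methylpent-3-en-1-yl)-1,3,2-dioxaborinane F4.
   - Deprotonation of F3 with s-BuLi/TMEDA in cyclopentyl methyl ether at −60 °C should give the configurationally stable alpha-lithiated benzoate F5. Adding F4 forms the lithium boronate complex F6 with retention.
   - On warming, the homoprenyl group should migrate from boron to carbon with inversion and loss of the benzoate, giving 2-[(3S)-1-(tert-butyldimethylsilyloxy)-3,7-dimethyloct-6-en-3-yl]-5,5-dimethyl-1,3,2-dioxaborinane F7.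
   - Vinyllithium converts F7 into the lithium vinylboronate complex F8. Iodine followed by NaOMe (Zweifel olefination) replaces boron by vinyl with retention, giving 9 with the (R) configuration fixed by the starting diol.

2. Step 13. Direct allyl–alkenyl coupling without CO uptake may compete, transmetalation of the hindered stannane may be slow, C6=C7 may drift into conjugation with C9 during work-up, or the E geometry may erode through the anti allyl complex. The fallback is alkynylation followed by Meyer–Schuster rearrangement; it sets out from 19 and returns at 24.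
   - Copper-mediated coupling of 19 with 2-methylbut-3-yn-2-ol (CuI, K2CO3, NaI, DMF, rt) should substitute the primary allylic chloride without transposition. The product is the skipped enynol (3R,6E)-1-[2,4-bis(tert-butyldimethylsilyloxy)phenyl]-3-ethenyl-11-hydroxy-3,7,11-trimethyldodec-6-en-9-yn-1-one F9.
   - Meyer–Schuster rearrangement of the tertiary propargylic alcohol under monovalent gold catalysis (Ph3PAuNTf2, MeOH as additive, toluene, rt) should move the oxygen to C9 and form the C10=C11 alkene, giving 24.

3. Step 10. The allylic alcohol may be over-oxidised to the enal, conversion may stall, or oxidation may occur at C2 next to the ketone. The fallback is an ene-type allylic chlorination that feeds the same allylpalladium intermediate; it sets out from 16 and returns at 24, bypassing 17 and 19.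
   - NCS with catalytic PhSeCl in CH2Cl2 should convert the prenyl terminus into the transposed secondary allylic chloride (3R)-1-[2,4-bis(tert-butyldimethylsilyloxy)phenyl]-6-chloro-3-ethenyl-3,7-dimethyloct-7-en-1-one F10 (both C6 epimers).
   - Under the conditions of step 13 with 22 and 23, F10 should ionise to the same eta-3-allyl complex of divalent palladium as 19 and, after syn/anti equilibration, give 24.

Further compounds
F1 | step 4 | (S)-butane-1,3-diol | C[C@H](O)CCO
F2 | step 4 | (S)-4-(tert-butyldimethylsilyloxy)butan-2-ol | C[C@H](O)CCO[Si](C)(C)C(C)(C)C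
F3 | step 4 | (S)-4-(tert-butyldimethylsilyloxy)butan-2-yl 2,4,6-triisopropylbenzoate | C[C@H](OC(=O)c1c(C(C)C)cc(C(C)C)cc1C(C)C)CCO[Si](C)(C)C(C)(C)C
F4 | step 4 | 5,5-dimethyl-2-(4-methylpent-3-en-1-yl)-1,3,2-dioxaborinane | CC(C)=CCCB1OCC(C)(C)CO1
F5 | step 4 | alpha-lithiated benzoate of F3 | C[C@]([Li])(OC(=O)c1c(C(C)C)cc(C(C)C)cc1C(C)C)CCO[Si](C)(C)C(C)(C)C
F6 | step 4 | lithium boronate complex from F5 and F4 | [Li+].C[C@]([B-]1(CCC=C(C)C)OCC(C)(C)CO1)(OC(=O)c1c(C(C)C)cc(C(C)C)cc1C(C)C)CCO[Si](C)(C)C(C)(C)C
F7 | step 4 | 2-[(3S)-1-(tert-butyldimethylsilyloxy)-3,7-dimethyloct-6-en-3-yl]-5,5-dimethyl-1,3,2-dioxaborinane | CC1(C)COB(OC1)[C@](C)(CCC=C(C)C)CCO[Si](C)(C)C(C)(C)C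
F8 | step 4 | lithium vinylboronate complex of F7 | [Li+].C=C[B-]1(OCC(C)(C)CO1)[C@](C)(CCC=C(C)C)CCO[Si](C)(C)C(C)(C)C
F9 | step 13 | (3R,6E)-1-[2,4-bis(tert-butyldimethylsilyloxy)phenyl]-3-ethenyl-11-hydroxy-3,7,11-trimethyldodec-6-en-9-yn-1-one | C=C[C@](C)(CC/C=C(\C)CC#CC(C)(C)O)CC(=O)c1ccc(O[Si](C)(C)C(C)(C)C)cc1O[Si](C)(C)C(C)(C)C
F10 | step 10 | (3R)-1-[2,4-bis(tert-butyldimethylsilyloxy)phenyl]-6-chloro-3-ethenyl-3,7-dimethyloct-7-en-1-one (both C6 epimers) | C=C[C@](C)(CCC(Cl)C(C)=C)CC(=O)c1ccc(O[Si](C)(C)C(C)(C)C)cc1O[Si](C)(C)C(C)(C)C
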